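Assumption: the 3′–6″ biaryl axis is not a fixed stereo-element (none is given in the target), so C2″ (S) is the only stereocentre to control. Plain and single-primed locants refer to the flavone unit, double-primed locants to the flavanone unit.

**Retrosynthetic overview**
1. Target ⇒ its tri-O-benzyl ether; hydrogenolysis is last, and both methyl ethers are carried from the start.
2. Key disconnection: the C3′–C6″ biaryl bond. Both carbons are innately nucleophilic (each ortho to oxygen), so C3′ is reversed to an aryl-cation (aromatic enolonium) equivalent, an ortho-methoxyaryllead triacetate, and joined to C6″ of the intact (2S)-flavanone under direction by its 5-OH.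
3. Flavone half: ring C is closed by oxidative cyclisation of a 2′-hydroxychalcone made from 3-bromo-4-methoxybenzaldehyde; then Br → SnBu3 → Pb(OAc)3.
4. Flavanone half: ring C is closed first as a chromone; C2″ (S) is then set by Rh-catalysed asymmetric 1,4-addition of 4-methoxyphenylboronic acid, and peri-selective 5-O-debenzylation frees the directing phenol.
5. Ring order: ring A of both halves is bought (phloroacetophenone, one common intermediate); the two rings C are made in parallel; biaryl union, then deprotection.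

**Route**

Step 1
Reactants: 1 2′,4′,6′-trihydroxyacetophenone
Product: 2 1-[2,4-bis(benzyloxy)-6-hydroxyphenyl]ethan-1-one
Conditions: BnBr (2.2 equiv), K2CO3 (2.5 equiv), DMF, 0 °C to rt
Reagents that add atoms: benzyl bromide BrCc1ccccc1
Why: Williamson etherification benzylates the two most acidic, non-chelated phenols, while the remaining ortho OH is hydrogen-bonded to the acetyl carbonyl and stays free.

Step 2
Reactants: 2 1-[2,4-bis(benzyloxy)-6-hydroxyphenyl]ethan-1-one; 3 3-bromo-4-methoxybenzaldehyde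
Product: 4 (E)-1-[2,4-bis(benzyloxy)-6-hydroxyphenyl]-3-(3-bromo-4-methoxyphenyl)prop-2-en-1-one
Conditions: KOH (50% aq.), EtOH/THF, rt, 36 h
Reagents that add atoms: none
Why: Claisen–Schmidt condensation of the methyl ketone enolate with a non-enolisable aldehyde, followed by dehydration to the thermodynamically favoured E-enone.

Step 3
Reactants: 4 (E)-1-[2,4-bis(benzyloxy)-6-hydroxyphenyl]-3-(3-bromo-4-methoxyphenyl)prop-2-en-1-one
Product: 5 5,7-bis(benzyloxy)-2-(3-bromo-4-methoxyphenyl)-4H-chromen-4-one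
Conditions: I2 (10 mol%), DMSO, 130 °C
Reagents that add atoms: none
Why: Iodine/DMSO oxidative cyclisation closes ring C by oxa-Michael addition and then dehydrogenates by α-iodination and HI loss, with DMSO returning HI to I2; benzyl ethers and the aryl bromide are inert.

Step 4
Reactants: 5 5,7-bis(benzyloxy)-2-(3-bromo-4-methoxyphenyl)-4H-chromen-4-one
Product: 6 5,7-bis(benzyloxy)-2-[4-methoxy-3-(tributylstannyl)phenyl]-4H-chromen-4-one
Conditions: (Bu3Sn)2 (1.5 equiv), Pd(PPh3)4 (5 mol%), toluene, 110 °C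
Reagents that add atoms: hexabutylditin CCCC[Sn](CCCC)(CCCC)[Sn](CCCC)(CCCC)CCCC
Why: Palladium-catalysed stannylation of an aryl bromide with a distannane (oxidative addition, Sn–Sn transmetalation, reductive elimination) puts the tin exactly at C3′ and tolerates the flavone and benzyl ethers.

Step 5
Reactants: 2 1-[2,4-bis(benzyloxy)-6-hydroxyphenyl]ethan-1-one
Product: 8 5,7-bis(benzyloxy)-4H-chromen-4-one, via enaminone 7 (not isolated)
Conditions: Me2NCH(OMe)2 (3 equiv), toluene, 100 °C; then AcOH, 80 °C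
Reagents that add atoms: N,N-dimethylformamide dimethyl acetal COC(OC)N(C)C
Why: Enaminone chromone synthesis: the acetyl CH3 condenses with the amide acetal, and under acid the chelated phenol adds to the enaminone and expels dimethylamine to close ring C.

Step 6
Reactants: 8 5,7-bis(benzyloxy)-4H-chromen-4-one; 9 (4-methoxyphenyl)boronic acid
Product: 10 (2S)-5,7-bis(benzyloxy)-2-(4-methoxyphenyl)chroman-4-one
Conditions: 9 (2 equiv), [Rh(OH)(cod)]2 (1.5 mol%), (S)-MeO-F12-BIPHEP (3.3 mol%), toluene/H2O (10:1), 40 °C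
Reagents that add atoms: none
Why: Hayashi–Miyaura asymmetric 1,4-addition: the aryl–rhodium species of the electron-poor (S)-diphosphine inserts the chromone C2=C3 bond on one face, which sets C2 as S by the facial model that gives (S)-3-arylcyclohexanones with (S)-BINAP, and water protonates the rhodium enolate.

Step 7
Reactants: 10 (2S)-5,7-bis(benzyloxy)-2-(4-methoxyphenyl)chroman-4-one
Product: 11 (2S)-7-(benzyloxy)-5-hydroxy-2-(4-methoxyphenyl)chroman-4-one
Conditions: BCl3 (1.1 equiv), CH2Cl2, −78 °C, 20 min; then H2O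
Reagents that add atoms: none
Why: Chelation-controlled Lewis-acid ether cleavage: BCl3 bridges the C4 carbonyl and the peri 5-O-benzyl oxygen, so only that benzyl group is lost at −78 °C while the 7-O-benzyl ether and C2 are untouched.

Step 8
Reactants: 6 5,7-bis(benzyloxy)-2-[4-methoxy-3-(tributylstannyl)phenyl]-4H-chromen-4-one; 11 (2S)-7-(benzyloxy)-5-hydroxy-2-(4-methoxyphenyl)chroman-4-one
Product: 13 (2S)-7-(benzyloxy)-6-{5-[5,7-bis(benzyloxy)-4-oxo-4H-chromen-2-yl]-2-methoxyphenyl}-5-hydroxy-2-(4-methoxyphenyl)chroman-4-one, via aryllead triacetate 12 (not isolated)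
Conditions: 6 (1.05 equiv), Pb(OAc)4 (1.0 equiv), Hg(OAc)2 (5 mol%), CHCl3, 40 °C, 12 h; then 11 (0.9 equiv), pyridine (3 equiv), CHCl3, 60 °C
Reagents that add atoms: lead tetraacetate CC(=O)O[Pb](OC(C)=O)(OC(C)=O)OC(C)=O (its atoms remain in 12 only)
Why: Proposed new method: Hg(OAc)2-catalysed tin–lead exchange turns the innately nucleophilic C3′ of 6 into 12, an aryl-cation (aromatic enolonium) equivalent of tetravalent lead whose ortho-methoxy group is known to favour ligand coupling; the only free phenol of 11 (5-OH, able to chelate lead with the C4 carbonyl like the β-dicarbonyl substrates of this reaction) replaces an acetate, and ligand coupling then delivers the aryl group to the sole free ortho carbon C6″ (C8″ is para and outside the cyclic transition state, C4a is substituted and could not rearomatise), followed by rearomatisation and loss of Pb(OAc)2, with C2″ untouched by pyridine at 60 °C; the closest known reaction type is the Pinhey ortho-C-arylation of electron-rich phenols (3,5-dimethoxyphenol, mesitol) and 4-hydroxycoumarins with ortho-methoxyaryllead triacetates, here extended to a chelated 2-acylphenol and a flavone-bearing aryllead.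

Step 9
Reactants: 13 (2S)-7-(benzyloxy)-6-{5-[5,7-bis(benzyloxy)-4-oxo-4H-chromen-2-yl]-2-methoxyphenyl}-5-hydroxy-2-(4-methoxyphenyl)chroman-4-one
Product: 14 (2S)-6-[5-(5,7-dihydroxy-4-oxo-4H-chromen-2-yl)-2-methoxyphenyl]-5,7-dihydroxy-2-(4-methoxyphenyl)chroman-4-one
Conditions: H2 (1 atm), 10% Pd/C, EtOAc/MeOH, rt, stopped at full conversion
Reagents that add atoms: none
Why: Catalytic hydrogenolysis removes the three O-benzyl groups under neutral conditions that leave the methyl ethers, the flavone enone, the aryl ketone and the C2″ stereocentre intact.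

**Compound list**
1 | 2′,4′,6′-trihydroxyacetophenone | CC(=O)c1c(O)cc(O)cc1O | starting material
2 | 1-[2,4-bis(benzyloxy)-6-hydroxyphenyl]ethan-1-one | CC(=O)c1c(O)cc(OCc2ccccc2)cc1OCc1ccccc1 | intermediate
3 | 3-bromo-4-methoxybenzaldehyde | COc1ccc(C=O)cc1Br | starting material
4 | (E)-1-[2,4-bis(benzyloxy)-6-hydroxyphenyl]-3-(3-bromo-4-methoxyphenyl)prop-2-en-1-one | COc1ccc(/C=C/C(=O)c2c(O)cc(OCc3ccccc3)cc2OCc2ccccc2)cc1Br | intermediate
5 | 5,7-bis(benzyloxy)-2-(3-bromo-4-methoxyphenyl)-4H-chromen-4-one | COc1ccc(-c2cc(=O)c3c(OCc4ccccc4)cc(OCc4ccccc4)cc3o2)cc1Br | intermediate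
6 | 5,7-bis(benzyloxy)-2-[4-methoxy-3-(tributylstannyl)phenyl]-4H-chromen-4-one | COc1ccc(-c2cc(=O)c3c(OCc4ccccc4)cc(OCc4ccccc4)cc3o2)cc1[Sn](CCCC)(CCCC)CCCC | intermediate
7 | (E)-1-[2,4-bis(benzyloxy)-6-hydroxyphenyl]-3-(dimethylamino)prop-2-en-1-one | CN(C)/C=C/C(=O)c1c(O)cc(OCc2ccccc2)cc1OCc1ccccc1 | intermediate
8 | 5,7-bis(benzyloxy)-4H-chromen-4-one | O=c1ccoc2cc(OCc3ccccc3)cc(OCc3ccccc3)c12 | intermediate
9 | (4-methoxyphenyl)boronic acid | COc1ccc(B(O)O)cc1 | starting material
10 | (2S)-5,7-bis(benzyloxy)-2-(4-methoxyphenyl)chroman-4-one | COc1ccc([C@@H]2CC(=O)c3c(OCc4ccccc4)cc(OCc4ccccc4)cc3O2)cc1 | intermediate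
11 | (2S)-7-(benzyloxy)-5-hydroxy-2-(4-methoxyphenyl)chroman-4-one | COc1ccc([C@@H]2CC(=O)c3c(O)cc(OCc4ccccc4)cc3O2)cc1 | intermediate
12 | {5-[5,7-bis(benzyloxy)-4-oxo-4H-chromen-2-yl]-2-methoxyphenyl}lead triacetate | COc1ccc(-c2cc(=O)c3c(OCc4ccccc4)cc(OCc4ccccc4)cc3o2)cc1[Pb](OC(C)=O)(OC(C)=O)OC(C)=O | intermediate
13 | (2S)-7-(benzyloxy)-6-{5-[5,7-bis(benzyloxy)-4-oxo-4H-chromen-2-yl]-2-methoxyphenyl}-5-hydroxy-2-(4-methoxyphenyl)chroman-4-one | COc1ccc([C@@H]2CC(=O)c3c(cc(OCc4ccccc4)c(-c4cc(-c5cc(=O)c6c(OCc7ccccc7)cc(OCc7ccccc7)cc6o5)ccc4OC)c3O)O2)cc1 | intermediate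
14 | (2S)-6-[5-(5,7-dihydroxy-4-oxo-4H-chromen-2-yl)-2-methoxyphenyl]-5,7-dihydroxy-2-(4-methoxyphenyl)chroman-4-one | COc1ccc([C@@H]2CC(=O)c3c(cc(O)c(-c4cc(-c5cc(=O)c6c(O)cc(O)cc6o5)ccc4OC)c3O)O2)cc1 | target

**Totals**
Total step count: 9.
Longest linear sequence: 6 steps (steps 1, 2, 3, 4, 8, 9; the flavanone branch, steps 1, 5, 6, 7, 8, 9, is equally long).

**Three steps most likely to fail**

Step 8 (biaryl union). A chelated 2-acylphenol is a weaker partner for tetravalent lead than the phenols on which this arylation is established. Coupling at C4a, oxidation of the phenol by residual Pb(OAc)4, or protodestannylation of 6 could compete. The fallback sets out from 11 and 5 and returns at 13. It moves the reversed polarity to ring A and uses C3′ in its innate nucleophilic sense. Compound 11 is iodinated ortho to the free phenol with benzyltrimethylammonium dichloroiodate and CaCO3 in CH2Cl2/MeOH at rt to give (2S)-7-(benzyloxy)-5-hydroxy-6-iodo-2-(4-methoxyphenyl)chroman-4-one F1. Bromide 5 is borylated with bis(pinacolato)diboron, Pd(dppf)Cl2 and KOAc in dioxane at 90 °C to give 5,7-bis(benzyloxy)-2-[4-methoxy-3-(4,4,5,5-tetramethyl-1,3,2-dioxaborolan-2-yl)phenyl]-4H-chromen-4-one F2. Coupling of F1 with F2 (Pd(OAc)2, SPhos, K3PO4, toluene/H2O, 60 °C) gives 13.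

Step 6 (asymmetric 1,4-addition). The peri 5-benzyloxy group and the electron-rich boronic acid may slow insertion, and the level and sense of induction must be confirmed by chiral HPLC and CD; if the sense is opposite, the (R)-ligand is used. The fallback sets out from 2 and returns at 10. Compound 2 is condensed with 4-methoxybenzaldehyde (KOH, EtOH, rt) to give (E)-1-[2,4-bis(benzyloxy)-6-hydroxyphenyl]-3-(4-methoxyphenyl)prop-2-en-1-one F3. Cyclisation with NaOAc in refluxing EtOH gives rac-5,7-bis(benzyloxy)-2-(4-methoxyphenyl)chroman-4-one F4. Preparative chiral supercritical-fluid chromatography on an amylose tris(3,5-dimethylphenylcarbamate) phase delivers 10; the unwanted (2R)-enantiomer is recycled with base through F3.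

Step 7 (selective 5-O-debenzylation). Lewis-acid activation of the carbonyl could open the acid-sensitive 4′-methoxyflavanone ring, which would racemise C2, or could also cleave the 7-O-benzyl ether. The fallback sets out from 10 and returns at 11. Both benzyl groups of 10 are removed by neutral hydrogenolysis (H2, 10% Pd/C, EtOAc) to give (2S)-5,7-dihydroxy-2-(4-methoxyphenyl)chroman-4-one F5. The non-chelated 7-OH alone is then benzylated under neutral Mitsunobu conditions (BnOH, PPh3, DIAD, THF, 0 °C) to give 11.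

**Further compounds**
F1 | step 8 | (2S)-7-(benzyloxy)-5-hydroxy-6-iodo-2-(4-methoxyphenyl)chroman-4-one | COc1ccc([C@@H]2CC(=O)c3c(cc(OCc4ccccc4)c(I)c3O)O2)cc1
F2 | step 8 | 5,7-bis(benzyloxy)-2-[4-methoxy-3-(4,4,5,5-tetramethyl-1,3,2-dioxaborolan-2-yl)phenyl]-4H-chromen-4-one | COc1ccc(-c2cc(=O)c3c(OCc4ccccc4)cc(OCc4ccccc4)cc3o2)cc1B1OC(C)(C)C(C)(C)O1
F3 | step 6 | (E)-1-[2,4-bis(benzyloxy)-6-hydroxyphenyl]-3-(4-methoxyphenyl)prop-2-en-1-one | COc1ccc(/C=C/C(=O)c2c(O)cc(OCc3ccccc3)cc2OCc2ccccc2)cc1
F4 | step 6 | rac-5,7-bis(benzyloxy)-2-(4-methoxyphenyl)chroman-4-one | COc1ccc(C2CC(=O)c3c(OCc4ccccc4)cc(OCc4ccccc4)cc3O2)cc1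
F5 | step 7 | (2S)-5,7-dihydroxy-2-(4-methoxyphenyl)chroman-4-one | COc1ccc([C@@H]2CC(=O)c3c(O)cc(O)cc3O2)cc1
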